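We cannot spend one incoming ligand twice, and in this flask each exchange may spend two: one enters the complex, and the leaving ligand it frees can hold a second as idle adduct.

the same everywhere: starting complex 23 mM
- birch: incoming ligand 29 mM; run made earlier
- maple: incoming ligand 43 mM; run made earlier
- flask: incoming ligand 57.5 mM; time 2.0 min

| run | time / min | starting complex / % | complex with three exchanged / % |
|---|---|---|---|
| birch | 0.200 | 38.0 | 1.0 |
| birch | 0.667 | 28.1 | 0.3 |
| birch | 1.00 | 26.5 | 0 |
| birch | 1.50 | 24.9 | 0.5 |
| birch | 2.50 | 24.2 | 0 |
| maple | 0.200 | 20.9 | 2.4 |
| maple | 0.667 | 11.2 | 0.9 |
| maple | 1.00 | 9.4 | 0 |
| maple | 1.50 | 8.2 | 1.4 |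
| maple | 2.50 | 6.9 | 1.1 |

(each reading ± 0.5 percentage points)

- amounts and yields of leaving ligand count idle adduct too
- reactions considered so far: starting complex + incoming ligand <-> leaving ligand + complex with one exchanged; complex with one exchanged + incoming ligand <-> leaving ligand + complex with two exchanged; complex with two exchanged + incoming ligand <-> leaving ligand + complex with three exchanged; complex with three exchanged + incoming ligand <-> leaving ligand + complex with four exchanged; leaving ligand + incoming ligand <-> idle adduct
- the earlier runs do not show how much of incoming ligand is bound; that part of a forecast is a guess

* part of the starting complex that has reacted at 2.0 min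
* share of the unused incoming ligand that is free and not bound as idle adduct, at 2.0 min

So, for whoever takes over the bench, we count turnovers. Half the incoming ligand charged, divided by the starting complex charged, is the payable count, the exchanges per starting complex at which every incoming ligand has been spent this way: 1.25 for the flask.

Written as a share of one exchange per starting complex, the count is 93.5% in the maple run, where the last reading shows 93.1% of the starting complex reacted, but 63.0% in the birch run, where it shows 75.8%, so the count is a rough mark. Maple's starting complex moved from 9.4% at 1.00 min to 6.9% at 2.50 min, so we reckon by amounts, as under thermodynamic control.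

Add nothing to the flask: the count is reckoned from its charges. We expect a few percent of starting complex left, and free incoming ligand about equal to free leaving ligand, though the runs do not show how much that is.

The forecast says 97% reacted and 40% free, adding “Second exchange would lower this”.

The flask gives 97.6% reacted and 14.2% free, 26 percentage points below the forecast.

    starting complex + incoming ligand ⇌ leaving ligand + complex with one exchanged (K = 29.0, k = 11.0 /M/s)
    complex with one exchanged + incoming ligand ⇌ leaving ligand + complex with two exchanged (K = 0.200, k = 1.20 /M/s)
    complex with two exchanged + incoming ligand ⇌ leaving ligand + complex with three exchanged (K = 0.230, k = 56.0 /M/s)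
    complex with three exchanged + incoming ligand ⇌ leaving ligand + complex with four exchanged (K = 0.130, k = 1.20 /M/s)
    leaving ligand + incoming ligand ⇌ idle adduct, settled at all times (K = 1600 /M)

At 2.00 min the flask holds 3.77 mM of free leaving ligand and 24.8 mM of idle adduct, which makes 1.24 exchanges per starting complex charged, against the count of 1.25. Its free incoming ligand is 4.11 mM. A neighbouring flask, charged with 14 mM of starting complex, has a count of 2.05 and makes 1.89 exchanges per starting complex by the same time. Its complex with one exchanged stands at 45.5%, and 22.0% of its unused incoming ligand is free.

The earlier runs and the new flask were generated by integration from invented constants; scatter was added.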